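**Retrosynthetic overview**

1. The target is read as (2S)-naringenin joined through C3′–C3‴ to (2R,3R)-aromadendrin; the last step is hydrogenolysis of its heptabenzyl ether 22.
2. Key disconnection: O1–C8a and C4–C4a are cut in both halves at once, so both pyranone rings C open to the acyclic biaryl bis(β-hydroxy ester) 11 plus two molecules of 3,5-bis(benzyloxy)benzyne (three components, four bonds, two rings).
3. Enabling feature: in each chroman-4-one, O1 and the C4 carbonyl sit on adjacent carbons C8a and C4a of ring A, and the C5 oxygen is ortho to C4a. A 3-alkoxy aryne accepts exactly this pattern (oxygen nucleophile at the remote carbon, acyl group at the carbon next to the alkoxy group), and both halves share it.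
4. 11 comes from Suzuki coupling (C3′–C3‴) of two 3-bromo-4-benzyloxyphenyl units that already carry all three stereocenters: an anti-glycolate Mukaiyama aldol sets C2/C3 of the dihydroflavonol half, an asymmetric transfer hydrogenation sets C2 of the flavanone half.
5. Ring order: the two rings B are bought and joined to the biaryl; rings A and C of both halves are then attached and closed together in the key step.

Key step: step 12

Remark: the L-proline-derived (S)-diamine promoter is taken to give the (2R,3R) anti adduct with aromatic aldehydes, so it is used in step 3; all seven hydroxyls are carried as benzyl ethers.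

**Route**

Step 1
Reactants: 1 2-(benzyloxy)acetyl chloride
Product: 2 S-ethyl 2-(benzyloxy)ethanethioate
Conditions: EtSH, Et3N, CH2Cl2, 0 °C to rt
Reagents that add atoms: ethanethiol, CCS
Why: Acyl substitution of an acid chloride by a thiol (thioesterification) is fast and clean with an amine base.

Step 2
Reactants: 2 S-ethyl 2-(benzyloxy)ethanethioate
Product: 3 (Z)-{[2-(benzyloxy)-1-(ethylsulfanyl)ethenyl]oxy}trimethylsilane
Conditions: LiN(i-Pr)2, TMSCl, THF, −78 °C
Reagents that add atoms: chlorotrimethylsilane, C[Si](C)(C)Cl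
Why: Kinetic enolization of the thioester and O-silylation in situ should give the ketene silyl acetal, the (Z) isomer (SEt cis to OBn) being the expected kinetic product.

Step 3
Reactants: 3 (Z)-{[2-(benzyloxy)-1-(ethylsulfanyl)ethenyl]oxy}trimethylsilane; 4 4-(benzyloxy)-3-bromobenzaldehyde
Product: 5 S-ethyl (2R,3R)-2-(benzyloxy)-3-[4-(benzyloxy)-3-bromophenyl]-3-hydroxypropanethioate
Conditions: Sn(OTf)2, (S)-1-ethyl-2-(piperidin-1-ylmethyl)pyrrolidine, Bu2Sn(OAc)2, CH2Cl2, −78 °C; aq. NaHCO3
Reagents that add atoms: none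
Why: Asymmetric Mukaiyama aldol addition promoted by the chiral divalent tin triflate–diamine complex, in which coordination of the benzyloxy oxygen to tin should turn the addition anti and the diamine should shield one face of the bound aldehyde, sets both the (2R) and the (3R) center.

Step 4
Reactants: 5 S-ethyl (2R,3R)-2-(benzyloxy)-3-[4-(benzyloxy)-3-bromophenyl]-3-hydroxypropanethioate
Product: 6 methyl (2R,3R)-2-(benzyloxy)-3-[4-(benzyloxy)-3-bromophenyl]-3-hydroxypropanoate
Conditions: AgOCOCF3, MeOH/THF, rt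
Reagents that add atoms: methanol, CO
Why: Thiophilic silver-ion activation should turn the thioester into the methyl ester (transesterification) without base, so neither epimerization of the anti pair nor retro-aldol cleavage is invited.

Step 5
Reactants: 7 1-[4-(benzyloxy)-3-bromophenyl]ethan-1-one
Product: 8 methyl 3-[4-(benzyloxy)-3-bromophenyl]-3-oxopropanoate
Conditions: NaH, (MeO)2CO, THF, reflux; AcOH quench
Reagents that add atoms: dimethyl carbonate, COC(=O)OC
Why: Crossed Claisen condensation of the methyl ketone enolate with dimethyl carbonate is driven by formation of the β-keto ester enolate.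

Step 6
Reactants: 8 methyl 3-[4-(benzyloxy)-3-bromophenyl]-3-oxopropanoate
Product: 9 methyl (3S)-3-[4-(benzyloxy)-3-bromophenyl]-3-hydroxypropanoate
Conditions: RuCl(p-cymene)[(S,S)-TsDPEN] (1 mol %), HCO2H/Et3N (5:2), DMF, 40 °C
Reagents that add atoms: none
Why: Noyori–Ikariya asymmetric transfer hydrogenation of the aryl ketone should deliver hydride to the face that gives the (S) benzylic alcohol, as for acetophenone-type ketones with the (S,S) ligand, and should leave the aryl bromide and the benzyl ether untouched.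

Step 7
Reactants: 9 methyl (3S)-3-[4-(benzyloxy)-3-bromophenyl]-3-hydroxypropanoate
Product: 10 methyl (3S)-3-[4-(benzyloxy)-3-(4,4,5,5-tetramethyl-1,3,2-dioxaborolan-2-yl)phenyl]-3-hydroxypropanoate
Conditions: B2pin2, PdCl2(dppf), KOAc, 1,4-dioxane, 85 °C
Reagents that add atoms: bis(pinacolato)diboron, CC1(C)OB(OC1(C)C)B1OC(C)(C)C(C)(C)O1
Why: Miyaura borylation of an aryl bromide tolerates the free secondary alcohol and the ester under the weak acetate base.

Step 8
Reactants: 10 methyl (3S)-3-[4-(benzyloxy)-3-(4,4,5,5-tetramethyl-1,3,2-dioxaborolan-2-yl)phenyl]-3-hydroxypropanoate; 6 methyl (2R,3R)-2-(benzyloxy)-3-[4-(benzyloxy)-3-bromophenyl]-3-hydroxypropanoate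
Product: 11 methyl (2R,3R)-2-(benzyloxy)-3-{2',6-bis(benzyloxy)-5'-[(1S)-1-hydroxy-3-methoxy-3-oxopropyl]biphenyl-3-yl}-3-hydroxypropanoate
Conditions: Pd(OAc)2, SPhos, K3PO4, toluene/H2O, 50 °C
Reagents that add atoms: none
Why: Suzuki–Miyaura coupling with a dialkylbiarylphosphine ligand should form the 2,2'-dialkoxy biaryl bond at a temperature low enough to spare the β-hydroxy esters.

Step 9
Reactants: 12 3,5-bis(benzyloxy)phenol
Product: 13 3,5-bis(benzyloxy)phenyl N-isopropylcarbamate
Conditions: i-PrNCO, Et3N (cat.), CH2Cl2, rt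
Reagents that add atoms: isopropyl isocyanate, CC(C)N=C=O
Why: Addition of the phenol to the isocyanate (carbamoylation) installs a directing group that can later be removed under mild conditions.

Step 10
Reactants: 13 3,5-bis(benzyloxy)phenyl N-isopropylcarbamate
Product: 16 3,5-bis(benzyloxy)-2-(trimethylsilyl)phenyl N-isopropylcarbamate, via N-silyl carbamate 14 (not isolated), via N-silyl C-silyl carbamate 15 (not isolated)
Conditions: TBSOTf, TMEDA, Et2O, 0 °C to rt; n-BuLi, TMEDA, −78 °C; TMSCl, −78 °C to rt; aq. NaHSO4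
Reagents that add atoms: chlorotrimethylsilane, C[Si](C)(C)Cl
Why: Directed ortho-metalation of the carbamate, protected on nitrogen in situ, should take place at C2 (C6 is equivalent), the site flanked by the carbamate and a benzyloxy group, and the aryllithium is quenched on silicon.

Step 11
Reactants: 16 3,5-bis(benzyloxy)-2-(trimethylsilyl)phenyl N-isopropylcarbamate
Product: 18 3,5-bis(benzyloxy)-2-(trimethylsilyl)phenyl trifluoromethanesulfonate, via 3,5-bis(benzyloxy)-2-(trimethylsilyl)phenol 17 (not isolated)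
Conditions: DBU, Et2NH, MeCN, 40 °C; then PhNTf2, rt
Reagents that add atoms: N-phenylbis(trifluoromethanesulfonimide), O=S(=O)(N(c1ccccc1)S(=O)(=O)C(F)(F)F)C(F)(F)F
Why: Base-induced carbamate cleavage (loss of isopropyl isocyanate, trapped by diethylamine) followed by triflation of the phenoxide in the same flask should give the ortho-silyl aryl triflate without protodesilylation.

Step 12
Reactants: 11 methyl (2R,3R)-2-(benzyloxy)-3-{2',6-bis(benzyloxy)-5'-[(1S)-1-hydroxy-3-methoxy-3-oxopropyl]biphenyl-3-yl}-3-hydroxypropanoate; 18 3,5-bis(benzyloxy)-2-(trimethylsilyl)phenyl trifluoromethanesulfonate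
Product: 22 (2R,3R)-3,5,7-tris(benzyloxy)-2-{4-(benzyloxy)-3-[2-(benzyloxy)-5-((2S)-5,7-bis(benzyloxy)-4-oxochroman-2-yl)phenyl]phenyl}chroman-4-one, via bis(trimethylsilyl) ether 19 (not isolated), via 3,5-bis(benzyloxy)benzyne 20 (not isolated), via mono-annulated silyl ether 21 (not isolated)
Conditions: HN(SiMe3)2, TMSOTf (cat.), CH2Cl2, rt, evaporation; then 18 (4 equiv in all, two of which are incorporated, one per ring A), KF, 18-crown-6, THF, 0 °C to rt; aq. NH4Cl
Reagents that add atoms: second molecule of 3,5-bis(benzyloxy)-2-(trimethylsilyl)phenyl trifluoromethanesulfonate 18, C[Si](C)(C)c1c(OS(=O)(=O)C(F)(F)F)cc(OCc2ccccc2)cc1OCc1ccccc1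
Why: Proposed new method: fluoride should cleave both O–SiMe3 bonds of 19 to proton-free potassium alkoxides and release aryne 20 from 18, and two molecules of 18 are consumed because each benzylic alkoxide adds to one aryne at the carbon remote from the flanking benzyloxy group (future C8a), after which the aryl anion left at the carbon next to that benzyloxy group (future C4a) attacks the ester carbonyl and expels methoxide. The closest known reaction type is the fluoride-mediated annulation of arynes with ortho-hydroxy or ortho-amino benzoate esters to xanthones and acridones, which has not been shown for aliphatic β-silyloxy esters or twice on one substrate. Each ring C closes by an anionic 6-exo-trig acyl substitution (aryl carbanion onto C4), and the two closures may occur in either order (21 shows the dihydroflavonol ring closed first). No stereocenter is formed: C2 and C3 of the dihydroflavonol half and C2 of the flavanone half are carried over from 11, because only O–Si and acyl C–O bonds are broken, and the trans C2/C3 relationship is already coded in the anti (2R,3R) ester. The regioselectivity needed (oxygen to C8a, acyl to C4a) is secured by the C5 benzyloxy group ortho to the aryne, which polarizes the triple bond and stabilizes the adjacent carbanion; capture of the anion by the ester rather than by a proton is secured by the absence of any O–H in 19 and by the aprotic medium. The excess of 18 allows for aryne lost to the methoxide set free.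

Step 13
Reactants: 22 (2R,3R)-3,5,7-tris(benzyloxy)-2-{4-(benzyloxy)-3-[2-(benzyloxy)-5-((2S)-5,7-bis(benzyloxy)-4-oxochroman-2-yl)phenyl]phenyl}chroman-4-one
Product: 23 (2R,3R)-2-{3-[5-((2S)-5,7-dihydroxy-4-oxochroman-2-yl)-2-hydroxyphenyl]-4-hydroxyphenyl}-3,5,7-trihydroxychroman-4-one (CNP0201582.1)
Conditions: H2 (1 atm), Pd(OH)2/C, THF/MeOH, rt
Reagents that add atoms: none
Why: Hydrogenolysis of aryl and alkyl benzyl ethers at ambient pressure should free all seven hydroxyls without touching the stereocenters, as is usual for benzyl-protected flavanones and dihydroflavonols.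

**Compound list**

1 | 2-(benzyloxy)acetyl chloride | O=C(Cl)COCc1ccccc1 | starting material
2 | S-ethyl 2-(benzyloxy)ethanethioate | CCSC(=O)COCc1ccccc1 | intermediate
3 | (Z)-{[2-(benzyloxy)-1-(ethylsulfanyl)ethenyl]oxy}trimethylsilane | CCS/C(O[Si](C)(C)C)=C\OCc1ccccc1 | intermediate
4 | 4-(benzyloxy)-3-bromobenzaldehyde | O=Cc1ccc(OCc2ccccc2)c(Br)c1 | starting material
5 | S-ethyl (2R,3R)-2-(benzyloxy)-3-[4-(benzyloxy)-3-bromophenyl]-3-hydroxypropanethioate | CCSC(=O)[C@H](OCc1ccccc1)[C@H](O)c1ccc(OCc2ccccc2)c(Br)c1 | intermediate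
6 | methyl (2R,3R)-2-(benzyloxy)-3-[4-(benzyloxy)-3-bromophenyl]-3-hydroxypropanoate | COC(=O)[C@H](OCc1ccccc1)[C@H](O)c1ccc(OCc2ccccc2)c(Br)c1 | intermediate
7 | 1-[4-(benzyloxy)-3-bromophenyl]ethan-1-one | CC(=O)c1ccc(OCc2ccccc2)c(Br)c1 | starting material
8 | methyl 3-[4-(benzyloxy)-3-bromophenyl]-3-oxopropanoate | COC(=O)CC(=O)c1ccc(OCc2ccccc2)c(Br)c1 | intermediate
9 | methyl (3S)-3-[4-(benzyloxy)-3-bromophenyl]-3-hydroxypropanoate | COC(=O)C[C@H](O)c1ccc(OCc2ccccc2)c(Br)c1 | intermediate
10 | methyl (3S)-3-[4-(benzyloxy)-3-(4,4,5,5-tetramethyl-1,3,2-dioxaborolan-2-yl)phenyl]-3-hydroxypropanoate | COC(=O)C[C@H](O)c1ccc(OCc2ccccc2)c(B2OC(C)(C)C(C)(C)O2)c1 | intermediate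
11 | methyl (2R,3R)-2-(benzyloxy)-3-{2',6-bis(benzyloxy)-5'-[(1S)-1-hydroxy-3-methoxy-3-oxopropyl]biphenyl-3-yl}-3-hydroxypropanoate | COC(=O)C[C@H](O)c1ccc(OCc2ccccc2)c(-c2cc([C@@H](O)[C@@H](OCc3ccccc3)C(=O)OC)ccc2OCc2ccccc2)c1 | intermediate
12 | 3,5-bis(benzyloxy)phenol | Oc1cc(OCc2ccccc2)cc(OCc2ccccc2)c1 | starting material
13 | 3,5-bis(benzyloxy)phenyl N-isopropylcarbamate | CC(C)NC(=O)Oc1cc(OCc2ccccc2)cc(OCc2ccccc2)c1 | intermediate
14 | 3,5-bis(benzyloxy)phenyl N-(tert-butyldimethylsilyl)-N-isopropylcarbamate | CC(C)N([Si](C)(C)C(C)(C)C)C(=O)Oc1cc(OCc2ccccc2)cc(OCc2ccccc2)c1 | intermediate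
15 | 3,5-bis(benzyloxy)-2-(trimethylsilyl)phenyl N-(tert-butyldimethylsilyl)-N-isopropylcarbamate | CC(C)N([Si](C)(C)C(C)(C)C)C(=O)Oc1cc(OCc2ccccc2)cc(OCc2ccccc2)c1[Si](C)(C)C | intermediate
16 | 3,5-bis(benzyloxy)-2-(trimethylsilyl)phenyl N-isopropylcarbamate | CC(C)NC(=O)Oc1cc(OCc2ccccc2)cc(OCc2ccccc2)c1[Si](C)(C)C | intermediate
17 | 3,5-bis(benzyloxy)-2-(trimethylsilyl)phenol | C[Si](C)(C)c1c(O)cc(OCc2ccccc2)cc1OCc1ccccc1 | intermediate
18 | 3,5-bis(benzyloxy)-2-(trimethylsilyl)phenyl trifluoromethanesulfonate | C[Si](C)(C)c1c(OS(=O)(=O)C(F)(F)F)cc(OCc2ccccc2)cc1OCc1ccccc1 | intermediate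
19 | methyl (2R,3R)-2-(benzyloxy)-3-{2',6-bis(benzyloxy)-5'-[(1S)-3-methoxy-3-oxo-1-(trimethylsilyloxy)propyl]biphenyl-3-yl}-3-(trimethylsilyloxy)propanoate | COC(=O)C[C@H](O[Si](C)(C)C)c1ccc(OCc2ccccc2)c(-c2cc([C@@H](O[Si](C)(C)C)[C@@H](OCc3ccccc3)C(=O)OC)ccc2OCc2ccccc2)c1 | intermediate
20 | 3,5-bis(benzyloxy)benzyne (1,2-didehydro-3,5-bis(benzyloxy)benzene) | C1#CC(OCc2ccccc2)=CC(OCc2ccccc2)=C1 | intermediate
21 | methyl (3S)-3-{4-(benzyloxy)-3-[2-(benzyloxy)-5-((2R,3R)-3,5,7-tris(benzyloxy)-4-oxochroman-2-yl)phenyl]phenyl}-3-(trimethylsilyloxy)propanoate | COC(=O)C[C@H](O[Si](C)(C)C)c1ccc(OCc2ccccc2)c(-c2cc([C@H]3Oc4cc(OCc5ccccc5)cc(OCc5ccccc5)c4C(=O)[C@@H]3OCc3ccccc3)ccc2OCc2ccccc2)c1 | intermediate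
22 | (2R,3R)-3,5,7-tris(benzyloxy)-2-{4-(benzyloxy)-3-[2-(benzyloxy)-5-((2S)-5,7-bis(benzyloxy)-4-oxochroman-2-yl)phenyl]phenyl}chroman-4-one | O=C1C[C@@H](c2ccc(OCc3ccccc3)c(-c3cc([C@H]4Oc5cc(OCc6ccccc6)cc(OCc6ccccc6)c5C(=O)[C@@H]4OCc4ccccc4)ccc3OCc3ccccc3)c2)Oc2cc(OCc3ccccc3)cc(OCc3ccccc3)c21 | intermediate
23 | (2R,3R)-2-{3-[5-((2S)-5,7-dihydroxy-4-oxochroman-2-yl)-2-hydroxyphenyl]-4-hydroxyphenyl}-3,5,7-trihydroxychroman-4-one | O=C1C[C@@H](c2ccc(O)c(-c3cc([C@H]4Oc5cc(O)cc(O)c5C(=O)[C@@H]4O)ccc3O)c2)Oc2cc(O)cc(O)c21 | target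

**Step count and risks**

Total steps: 13. Longest linear sequence: 7 (steps 1, 2, 3, 4, 8, 12, 13).

Steps most likely to fail:

1. Step 12 (proposed new method). The aryl anion may be protonated before it reaches the ester, so that only O-arylation occurs. The alkoxides may fragment by retro-aldol cleavage. The methoxide released may open the new flavanone ring to a chalcone and erode C2. The fallback separates the two bond formations and uses known chemistry. It sets out from 11 and two molecules of 18. Fluoride-mediated O–H insertion of the aryne into the two free alcohols (KF, 18-crown-6, THF, −20 °C, retention at both carbinol centers) should give the bis(aryl ether) diester F1. Saponification (LiOH, THF/H2O) should give the diacid F2. Double intramolecular Friedel–Crafts acylation (TFAA, CH2Cl2, 0 °C) ortho to the ether oxygen of each electron-rich ring should close both rings C and return to the route at 22.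

2. Step 3. Facial and anti/syn control may be insufficient with this electron-rich, ortho-brominated aldehyde. The fallback uses substrate control and sets out from 9. Fráter–Seebach-type hydroxylation of the dianion (LiN(i-Pr)2, 2.2 equiv, THF, −78 to −20 °C; then 2-(phenylsulfonyl)-3-phenyloxaziridine), with attack anti to the aryl group of the chelate, should give the anti diol methyl (2R,3R)-3-[4-(benzyloxy)-3-bromophenyl]-2,3-dihydroxypropanoate F3. Selective benzylation of the more acidic α-hydroxyl (BnBr, Ag2O, CH2Cl2) returns to the route at 6.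

3. Step 13. Hydrogenolytic cleavage of the benzylic C2–O1 bonds (ring opening to dihydrochalcones) or incomplete removal of seven benzyl groups may occur. The fallback is non-reductive and sets out from 22: BCl3 with pentamethylbenzene as cation scavenger (CH2Cl2, −78 °C) should remove all benzyl groups and return at 23. This fallback makes no new compound (F0).

**Further compounds**

F1 | step 12 | methyl (2R,3R)-2-(benzyloxy)-3-[3,5-bis(benzyloxy)phenoxy]-3-{2',6-bis(benzyloxy)-5'-[(1S)-1-(3,5-bis(benzyloxy)phenoxy)-3-methoxy-3-oxopropyl]biphenyl-3-yl}propanoate | COC(=O)C[C@H](Oc1cc(OCc2ccccc2)cc(OCc2ccccc2)c1)c1ccc(OCc2ccccc2)c(-c2cc([C@@H](Oc3cc(OCc4ccccc4)cc(OCc4ccccc4)c3)[C@@H](OCc3ccccc3)C(=O)OC)ccc2OCc2ccccc2)c1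
F2 | step 12 | (2R,3R)-2-(benzyloxy)-3-[3,5-bis(benzyloxy)phenoxy]-3-{2',6-bis(benzyloxy)-5'-[(1S)-1-(3,5-bis(benzyloxy)phenoxy)-2-carboxyethyl]biphenyl-3-yl}propanoic acid | OC(=O)C[C@H](Oc1cc(OCc2ccccc2)cc(OCc2ccccc2)c1)c1ccc(OCc2ccccc2)c(-c2cc([C@@H](Oc3cc(OCc4ccccc4)cc(OCc4ccccc4)c3)[C@@H](OCc3ccccc3)C(=O)O)ccc2OCc2ccccc2)c1
F3 | step 3 | methyl (2R,3R)-3-[4-(benzyloxy)-3-bromophenyl]-2,3-dihydroxypropanoate | COC(=O)[C@H](O)[C@H](O)c1ccc(OCc2ccccc2)c(Br)c1
F0 | step 13 | none | none
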